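Two final percentages and one choice between them are asked, and these are the runs.

in all of them: gas 87 mM (held)
- zeta: starting material 0.085 M; temperature −20 °C; run made earlier
- beta: starting material 0.16 M; temperature −5 °C; run made earlier
- maple: starting material 0.20 M; temperature 5 °C; time 2.0 h
- ash: starting material 0.10 M; temperature −15 °C; time 3.0 h

| zeta: time / h | zeta: target / % | beta: time / min | beta: target / % |
|---|---|---|---|
| 0.250 | 6.9 | 8.00 | 15.2 |
| 0.500 | 14.7 | 12.0 | 21.3 |
| 0.667 | 17.2 | 20.0 | 31.8 |
| 0.833 | 21.6 | 25.0 | 35.8 |
| 1.33 | 30.6 | 40.0 | 46.9 |
| 2.50 | 44.6 | 60.0 | 50.6 |
| 3.00 | 47.8 | 90.0 | 50.7 |

(each reading ± 1 percentage point)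

- what was read earlier has a scatter of 1 percentage point, one standard deviation
- at the start none of the gas is in solution

1. the flask that ends with the higher amount of target, in percent of the starting material charged, or "neither" when 2 percentage points or less lies between them (maple / ash / neither)
2. final target, as a percentage of the starting material charged, in maple
3. final target, as a percentage of the starting material charged, in ash

I read the rate of target first. Beta starts at 1.14 h⁻¹ of its charge, but between 25.0 min and 40.0 min it runs at 0.444 h⁻¹, a fall by a factor 2.57. Shrinking starting material gives a factor 1.71 if each unit became target, which leaves a factor 1.50 unexplained. Then the beta readings stop rising near 50.7%, while zeta is still climbing at 47.8%. So I suppose a brake: a loss of target that grows with target and with the charge and also consumes starting material.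

Let s be loss rate over making rate with target equal to the charge. I replace the curve by its mean: target averages half its end y, so the mean ratio m is half of s·y, and the net share, one minus m over one plus m, must equal y. Beta gives m = 0.327 and s = 1.29. Hence 0.124 M is my brake charge C, the charge at which s equals one, a selectivity factor written as a concentration. I carry it unchanged across temperature, untested. Summed along the curve, this s spends 1.14 charges instead of one, but reading and use share that error.

Maple has s = 1.61, so y is 45.9%. Ash has s = 0.807, so y is 60.7%. Does ash get there? Start rate times time was 1.14 when the beta readings stopped rising. Ash, a third of the way from zeta to beta on a log scale, starts near 0.443 h⁻¹, and its product is larger, 1.33. I commit to ash, ending under 60.7%, with 45.9% for maple.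

The forecast says ash, with 38.5% for maple and 57% for ash: “I read this as a reversible uptake”.

The flasks give 50.3% for maple and 54.7% for ash, so ash ends higher.

    starting material + reagent → target + by-product (k = 0.0190 M⁻¹ s⁻¹, Ea = 67.0 kJ mol⁻¹)
    starting material + target → side product (k = 0.00770 M⁻¹ s⁻¹, Ea = 50.0 kJ mol⁻¹)
    gas ⇌ reagent, rate k3*(csat - [reagent]) (kL = 0.00690 s⁻¹)
    (constants at 5 °C)

Maple stops with 0% of its starting material left, and it is no balance: without the passing of starting material + target into side product, its target goes from 50.3% to >99.9%. That is the brake, and my 45.9% from C stands 4.4 percentage points under maple. For a neighbour flask, maple with 0.34 M of starting material, C gives s = 2.74 and y = 35.1%. That neighbour flask gives 35.9%, with 64.1% in side product.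

The numbers in the tables were computed on assumed constants, noise included.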